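## Retrosynthetic overview

- The target is (2R)-5,7,4'-trihydroxy-6,3',5'-triprenylflavanone. The plan rests on one feature: the ketone carbon C4 of ring C is bonded to C4a of ring A, which lies between the oxygen-bearing C5 and C8a. The only stereocentre, C2, sits on the O1–C2 ether bond.
- Ring C is closed last, at C4–C4a. The bromine at C4a is exchanged for lithium and the aryllithium is captured by a tethered N-methoxy-N-methylamide. Only removal of the three MOM groups follows.
- The amide carbon comes from the vinyl group of a branched allyl aryl ether (9-BBN hydroboration, oxidation, amidation). O1–C2 and the (R) centre come from an iridium-catalysed asymmetric allylic etherification.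
- The ring A partner is 2-bromo-3,5-bis(MOM-oxy)-4-prenylphenol, made from phloroglucinol. The ring B partner is a cinnamyl methyl carbonate, made from 3,5-dibromo-4-hydroxybenzaldehyde.
- Rings A and B are bought as arenes. Ring C is the only ring formed.

Key step: step 15

Assumption: L* is the antipode of O,O'-(1,1'-binaphthalene-2,2'-diyl) N,N-bis(1-phenylethyl)phosphoramidite (matched all-R or all-S form, both commercial) that turns cinnamyl methyl carbonate and lithium phenoxide into (R)-(1-phenoxyallyl)benzene; the ranking O > aryl > vinyl is the same in 19, so this antipode should give (R)-19.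

## Route

Step 1
Reactants: 1 phloroglucinol
Product: 2 5-(triisopropylsilyloxy)benzene-1,3-diol
Conditions: 1 (3 equiv), iPr3SiCl (1 equiv), imidazole, DMF, 0 °C → rt; excess 1 washed out with water
Reagents that add atoms: triisopropylsilyl chloride, CC(C)[Si](Cl)(C(C)C)C(C)C
Why: O-silylation of a phenol, in which the excess of the water-soluble triol should hold the reaction at the monosilyl stage and so set the later O1 apart from the other two oxygens.

Step 2
Reactants: 2 5-(triisopropylsilyloxy)benzene-1,3-diol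
Product: 3 [3,5-bis(methoxymethoxy)phenoxy]triisopropylsilane
Conditions: MOMCl, iPr2NEt, CH2Cl2, 0 °C → rt
Reagents that add atoms: chloromethyl methyl ether, COCCl
Why: MOM protection (O-alkylation of the two free phenols under amine base), conditions that leave the aryl silyl ether intact.

Step 3
Reactants: 3 [3,5-bis(methoxymethoxy)phenoxy]triisopropylsilane; 4 prenyl bromide
Product: 6 [3,5-bis(methoxymethoxy)-4-(3-methylbut-2-enyl)phenoxy]triisopropylsilane, via aryllithium 5 (not isolated)
Conditions: n-BuLi, THF, 0 °C; then 4, −78 °C → rt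
Reagents that add atoms: n-butyllithium, [Li]CCCC (lithium of 5 only)
Why: Directed ortho-metalation followed by SN2 alkylation: the position between the two chelating MOM ethers is the most activated and the bulky silyl ether shields the other two, so the prenyl group should enter only at the later C6.

Step 4
Reactants: 6 [3,5-bis(methoxymethoxy)-4-(3-methylbut-2-enyl)phenoxy]triisopropylsilane
Product: 7 3,5-bis(methoxymethoxy)-4-(3-methylbut-2-enyl)phenol
Conditions: Bu4NF, THF, 0 °C
Reagents that add atoms: none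
Why: Fluoride-induced desilylation frees only the O1 phenol, because MOM ethers and the alkene are inert to fluoride.

Step 5
Reactants: 7 3,5-bis(methoxymethoxy)-4-(3-methylbut-2-enyl)phenol
Product: 8 2-bromo-3,5-bis(methoxymethoxy)-4-(3-methylbut-2-enyl)phenol
Conditions: NBS (1.0 equiv), THF, −78 °C, dark
Reagents that add atoms: N-bromosuccinimide, O=C1CCC(=O)N1Br
Why: Electrophilic aromatic bromination: the trioxygenated phenol should react with NBS far faster than the trisubstituted alkene, the para position is blocked, and the two open ortho positions are equivalent by symmetry, so one equivalent should give a single monobromide.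

Step 6
Reactants: 9 3,5-dibromo-4-hydroxybenzaldehyde
Product: 10 3,5-dibromo-4-(methoxymethoxy)benzaldehyde
Conditions: MOMCl, iPr2NEt, CH2Cl2, 0 °C → rt
Reagents that add atoms: chloromethyl methyl ether, COCCl
Why: MOM protection of an acidic phenol, which gives a group that survives palladium catalysis, hydride and alkyllithium reagents.

Step 7
Reactants: 10 3,5-dibromo-4-(methoxymethoxy)benzaldehyde; 11 tributyl(3-methylbut-2-enyl)stannane
Product: 13 4-(methoxymethoxy)-3,5-bis(3-methylbut-2-enyl)benzaldehyde, via monoprenyl bromide 12 (not isolated)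
Conditions: 11 (2.4 equiv), Pd(PPh3)4 (5 mol %), DMF, 100 °C, degassed
Reagents that add atoms: none
Why: Twofold Stille coupling: the formyl group speeds oxidative addition of both C–Br bonds to zerovalent palladium, and the prenyl group should be transferred through its unsubstituted CH2 terminus, which gives the linear 3-methylbut-2-enyl groups.

Step 8
Reactants: 13 4-(methoxymethoxy)-3,5-bis(3-methylbut-2-enyl)benzaldehyde; 14 ethyl (triphenylphosphoranylidene)acetate
Product: 15 ethyl (E)-3-[4-(methoxymethoxy)-3,5-bis(3-methylbut-2-enyl)phenyl]acrylate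
Conditions: toluene, 80 °C
Reagents that add atoms: none
Why: Wittig olefination with a stabilised ylide is (E)-selective with aromatic aldehydes, and any (Z)-ester is removed by chromatography.

Step 9
Reactants: 15 ethyl (E)-3-[4-(methoxymethoxy)-3,5-bis(3-methylbut-2-enyl)phenyl]acrylate
Product: 16 (E)-3-[4-(methoxymethoxy)-3,5-bis(3-methylbut-2-enyl)phenyl]prop-2-en-1-ol
Conditions: iBu2AlH (2.3 equiv), CH2Cl2, −78 °C; aq potassium sodium tartrate
Reagents that add atoms: none
Why: 1,2-Reduction of the enoate by iBu2AlH at low temperature gives the allylic alcohol without touching the alkenes or the acetal.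

Step 10
Reactants: 16 (E)-3-[4-(methoxymethoxy)-3,5-bis(3-methylbut-2-enyl)phenyl]prop-2-en-1-ol
Product: 17 methyl (E)-3-[4-(methoxymethoxy)-3,5-bis(3-methylbut-2-enyl)phenyl]allyl carbonate
Conditions: ClCO2Me, pyridine, CH2Cl2, 0 °C
Reagents that add atoms: methyl chloroformate, COC(=O)Cl
Why: O-acylation with a chloroformate installs the carbonate leaving group that the iridium catalyst ionises.

Step 11
Reactants: 8 2-bromo-3,5-bis(methoxymethoxy)-4-(3-methylbut-2-enyl)phenol; 17 methyl (E)-3-[4-(methoxymethoxy)-3,5-bis(3-methylbut-2-enyl)phenyl]allyl carbonate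
Product: 19 (R)-2-bromo-1-{1-[4-(methoxymethoxy)-3,5-bis(3-methylbut-2-enyl)phenyl]allyloxy}-3,5-bis(methoxymethoxy)-4-(3-methylbut-2-enyl)benzene, via lithium aryloxide 18 (not isolated)
Conditions: 8 (1.2 equiv), LiN(SiMe3)2, THF, 0 °C; then 17, [Ir(cod)Cl]2 (2 mol %), L* (4 mol %, pre-activated with n-PrNH2), THF, rt; quenched as soon as 17 is consumed
Reagents that add atoms: LiN(SiMe3)2, [Li]N([Si](C)(C)C)[Si](C)(C)C (lithium of 18 only)
Why: Iridium-catalysed asymmetric allylic etherification: the cyclometalated iridium phosphoramidite ionises the linear carbonate to an η3-cinnamyl complex on one face, and the aryloxide attacks the aryl-bearing terminus anti to the metal, which gives the branched ether and sets C2 as (R) under catalyst control.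

Step 12
Reactants: 19 the (R)-allyl aryl ether
Product: 21 (R)-3-[2-bromo-3,5-bis(methoxymethoxy)-4-(3-methylbut-2-enyl)phenoxy]-3-[4-(methoxymethoxy)-3,5-bis(3-methylbut-2-enyl)phenyl]propan-1-ol, via B-alkyl-9-BBN adduct 20 (not isolated)
Conditions: 9-BBN (1.3 equiv), THF, 0 °C → rt; then 3 M NaOH, 30% H2O2, 0 °C
Reagents that add atoms: hydrogen peroxide, OO; 9-borabicyclo[3.3.1]nonane, B1C2CCCC1CCC2 (boron and ring of 20 only)
Why: Hydroboration–oxidation: 9-BBN adds to the monosubstituted alkene much faster than to the three trisubstituted prenyl alkenes and places boron on the terminal carbon, and alkaline peroxide replaces boron by hydroxyl without touching C2.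

Step 13
Reactants: 21 the (R)-primary alcohol
Product: 23 (R)-3-[2-bromo-3,5-bis(methoxymethoxy)-4-(3-methylbut-2-enyl)phenoxy]-3-[4-(methoxymethoxy)-3,5-bis(3-methylbut-2-enyl)phenyl]propanoic acid, via aldehyde 22 (not isolated)
Conditions: TEMPO (20 mol %), PhI(OAc)2 (2.3 equiv), MeCN–H2O, rt
Reagents that add atoms: water, O
Why: Oxoammonium (TEMPO) oxidation takes the primary alcohol through the aldehyde hydrate to the acid in a weakly acidic medium, where no base can trigger β-elimination from 22 and the prenyl alkenes and MOM ethers should persist.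

Step 14
Reactants: 23 the (R)-acid
Product: 25 (R)-3-[2-bromo-3,5-bis(methoxymethoxy)-4-(3-methylbut-2-enyl)phenoxy]-N-methoxy-3-[4-(methoxymethoxy)-3,5-bis(3-methylbut-2-enyl)phenyl]-N-methylpropanamide, via acyl imidazole 24 (not isolated)
Conditions: 1,1'-carbonyldiimidazole, CH2Cl2, 0 °C → rt; then MeNHOMe·HCl, rt
Reagents that add atoms: N,O-dimethylhydroxylamine hydrochloride, CNOC.Cl; 1,1'-carbonyldiimidazole, O=C(n1ccnc1)n1ccnc1 (imidazolyl of 24 only)
Why: Weinreb amide formation through the acyl imidazole needs no base stronger than imidazole, so the β-aryloxy group should stay in place and C2 keeps its configuration.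

Step 15
Reactants: 25 the (R)-bromo Weinreb amide
Product: 28 (R)-5,7-bis(methoxymethoxy)-2-[4-(methoxymethoxy)-3,5-bis(3-methylbut-2-enyl)phenyl]-6-(3-methylbut-2-enyl)chroman-4-one, via aryllithium 26 (not isolated), via lithium-chelated tetrahedral adduct 27 (not isolated)
Conditions: t-BuLi (2.1 equiv), THF–Et2O, 0.01 M, −100 °C → −78 °C; then AcOH in THF, −78 °C; pH 7 buffer
Reagents that add atoms: tert-butyllithium, [Li]C(C)(C)C (lithium of 26 and 27 only)
Why: The first equivalent of t-BuLi swaps the C4a bromine for lithium within minutes at −100 °C while the second destroys the tert-butyl bromide, and aryllithium 26, held by the C5 MOM oxygen and the amide carbonyl, adds to the amide carbon to make C4–C4a. This is a Parham cycloacylation, the reaction type by which o-bromoaryl ethers and o-bromoarylalkanes carrying a tethered N-methoxy-N-methylamide are converted into chroman-4-ones, indanones and tetralones. Ring C closes in the 6-exo-trig mode, with the carbonyl oxygen staying outside the new ring. No lasting stereocentre is created, since C4 of chelate 27 becomes trigonal again on quench, and C2 stays (R) because O1–C2 is never cleaved and no ketone enolate exists while base is present. The step needs exchange and closure to outrun removal of a C3 proton (which would expel the ring A aryloxide by E1cB) and intermolecular attack of the alkyllithium on the amide; the fast exchange of a bromide flanked by two oxygens, the low temperature, the dilution and the six-membered intramolecular transition state should secure this. Cold acetic acid releases ketone 28 only after all base is consumed, which guards against retro-oxa-Michael opening.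

Step 16
Reactants: 28 the (R)-tris-MOM flavanone
Product: 29 (2R)-5,7-dihydroxy-2-[4-hydroxy-3,5-bis(3-methylbut-2-enyl)phenyl]-6-(3-methylbut-2-enyl)chroman-4-one (target)
Conditions: 3 M aq HCl–MeOH, 45 °C, stopped at full conversion; pH 7 buffer work-up
Reagents that add atoms: none
Why: Acid-catalysed transacetalisation of aryl MOM ethers to methanol, established on prenylated flavanones, should be faster than protonation of the trisubstituted alkenes (chroman formation), and dilute acid does not open ring C to the chalcone, so C2 is retained.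

## Compound list

1 | phloroglucinol | Oc1cc(O)cc(O)c1 | starting material
2 | 5-(triisopropylsilyloxy)benzene-1,3-diol | CC(C)[Si](Oc1cc(O)cc(O)c1)(C(C)C)C(C)C | intermediate
3 | [3,5-bis(methoxymethoxy)phenoxy]triisopropylsilane | COCOc1cc(OCOC)cc(O[Si](C(C)C)(C(C)C)C(C)C)c1 | intermediate
4 | prenyl bromide | CC(C)=CCBr | starting material
5 | 2,6-bis(methoxymethoxy)-4-(triisopropylsilyloxy)phenyllithium | [Li]c1c(OCOC)cc(O[Si](C(C)C)(C(C)C)C(C)C)cc1OCOC | intermediate
6 | [3,5-bis(methoxymethoxy)-4-(3-methylbut-2-enyl)phenoxy]triisopropylsilane | CC(C)=CCc1c(OCOC)cc(O[Si](C(C)C)(C(C)C)C(C)C)cc1OCOC | intermediate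
7 | 3,5-bis(methoxymethoxy)-4-(3-methylbut-2-enyl)phenol | CC(C)=CCc1c(OCOC)cc(O)cc1OCOC | intermediate
8 | 2-bromo-3,5-bis(methoxymethoxy)-4-(3-methylbut-2-enyl)phenol | Oc1cc(OCOC)c(CC=C(C)C)c(OCOC)c1Br | intermediate
9 | 3,5-dibromo-4-hydroxybenzaldehyde | O=Cc1cc(Br)c(O)c(Br)c1 | starting material
10 | 3,5-dibromo-4-(methoxymethoxy)benzaldehyde | COCOc1c(Br)cc(C=O)cc1Br | intermediate
11 | tributyl(3-methylbut-2-enyl)stannane | CC(C)=CC[Sn](CCCC)(CCCC)CCCC | starting material
12 | 3-bromo-4-(methoxymethoxy)-5-(3-methylbut-2-enyl)benzaldehyde | COCOc1c(Br)cc(C=O)cc1CC=C(C)C | intermediate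
13 | 4-(methoxymethoxy)-3,5-bis(3-methylbut-2-enyl)benzaldehyde | COCOc1c(CC=C(C)C)cc(C=O)cc1CC=C(C)C | intermediate
14 | ethyl (triphenylphosphoranylidene)acetate | CCOC(=O)C=P(c1ccccc1)(c1ccccc1)c1ccccc1 | starting material
15 | ethyl (E)-3-[4-(methoxymethoxy)-3,5-bis(3-methylbut-2-enyl)phenyl]acrylate | CCOC(=O)/C=C/c1cc(CC=C(C)C)c(OCOC)c(CC=C(C)C)c1 | intermediate
16 | (E)-3-[4-(methoxymethoxy)-3,5-bis(3-methylbut-2-enyl)phenyl]prop-2-en-1-ol | OC/C=C/c1cc(CC=C(C)C)c(OCOC)c(CC=C(C)C)c1 | intermediate
17 | methyl (E)-3-[4-(methoxymethoxy)-3,5-bis(3-methylbut-2-enyl)phenyl]allyl carbonate | COC(=O)OC/C=C/c1cc(CC=C(C)C)c(OCOC)c(CC=C(C)C)c1 | intermediate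
18 | lithium 2-bromo-3,5-bis(methoxymethoxy)-4-(3-methylbut-2-enyl)phenoxide | [Li+].[O-]c1cc(OCOC)c(CC=C(C)C)c(OCOC)c1Br | intermediate
19 | (R)-branched allyl aryl ether | C=C[C@@H](Oc1cc(OCOC)c(CC=C(C)C)c(OCOC)c1Br)c1cc(CC=C(C)C)c(OCOC)c(CC=C(C)C)c1 | intermediate
20 | (R)-B-(3-aryl-3-aryloxypropyl)-9-borabicyclo[3.3.1]nonane | C1CC2CCCC(C1)B2CC[C@@H](Oc1cc(OCOC)c(CC=C(C)C)c(OCOC)c1Br)c1cc(CC=C(C)C)c(OCOC)c(CC=C(C)C)c1 | intermediate
21 | (R)-3-aryl-3-aryloxypropan-1-ol | OCC[C@@H](Oc1cc(OCOC)c(CC=C(C)C)c(OCOC)c1Br)c1cc(CC=C(C)C)c(OCOC)c(CC=C(C)C)c1 | intermediate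
22 | (R)-3-aryl-3-aryloxypropanal | O=CC[C@@H](Oc1cc(OCOC)c(CC=C(C)C)c(OCOC)c1Br)c1cc(CC=C(C)C)c(OCOC)c(CC=C(C)C)c1 | intermediate
23 | (R)-3-aryl-3-aryloxypropanoic acid | OC(=O)C[C@@H](Oc1cc(OCOC)c(CC=C(C)C)c(OCOC)c1Br)c1cc(CC=C(C)C)c(OCOC)c(CC=C(C)C)c1 | intermediate
24 | (R)-acyl imidazole of 23 | O=C(C[C@@H](Oc1cc(OCOC)c(CC=C(C)C)c(OCOC)c1Br)c1cc(CC=C(C)C)c(OCOC)c(CC=C(C)C)c1)n1ccnc1 | intermediate
25 | (R)-bromo Weinreb amide (key-step precursor) | CON(C)C(=O)C[C@@H](Oc1cc(OCOC)c(CC=C(C)C)c(OCOC)c1Br)c1cc(CC=C(C)C)c(OCOC)c(CC=C(C)C)c1 | intermediate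
26 | (R)-C4a aryllithium | CON(C)C(=O)C[C@@H](Oc1cc(OCOC)c(CC=C(C)C)c(OCOC)c1[Li])c1cc(CC=C(C)C)c(OCOC)c(CC=C(C)C)c1 | intermediate
27 | lithium alkoxide of the (2R)-4-[methoxy(methyl)amino]chroman-4-ol | CC(C)=CCc1cc([C@H]2CC([O-])(N(C)OC)c3c(cc(OCOC)c(CC=C(C)C)c3OCOC)O2)cc(CC=C(C)C)c1OCOC.[Li+] | intermediate
28 | (R)-target tris(methoxymethyl) ether | CC(C)=CCc1cc([C@H]2CC(=O)c3c(cc(OCOC)c(CC=C(C)C)c3OCOC)O2)cc(CC=C(C)C)c1OCOC | intermediate
29 | (2R)-5,7,4'-trihydroxy-6,3',5'-triprenylflavanone | CC(C)=CCc1cc([C@H]2CC(=O)c3c(cc(O)c(CC=C(C)C)c3O)O2)cc(CC=C(C)C)c1O | target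

Total step count: 16
Longest linear sequence: 11 steps (steps 1–5, then 11–16). The ring B branch (steps 6–10, then 11–16) is equally long.

## Steps most likely to fail

**1. Step 15.** A C3 proton may be transferred to the aryllithium or to t-BuLi, after which the ring A aryloxide is lost by β-elimination. The alkyllithium may also add to the amide before the exchange.

The fallback changes the internal electrophile to one without removable α-protons. It sets out from acid 23 and comes back at 28.
- n-BuLi (1 equiv, THF, −100 °C) converts 23 into the lithium carboxylate F1.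
- t-BuLi (2 equiv) then gives the aryllithium carboxylate F2.
- On slow warming F2 should close onto the carboxylate carbon, in the original acid variant of the Parham cyclisation, to the dilithium gem-diolate F3.
- A cold acetic acid quench of F3 gives 28.
- A carboxylate cannot be deprotonated at C3 by an aryllithium and does not support E1cB loss of the aryloxide.

**2. Step 11.** Three things may go wrong. The electron-rich benzylic ether may ionise reversibly on iridium, which erodes the enantiomeric purity. The ortho-bromo aryloxide may attack slowly. Attack may also leak to the linear terminus.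

The fallback sets C2 by reagent control and forms O1–C2 with inversion. It sets out from 16 and 8 and comes back at 21.
- Sharpless asymmetric epoxidation of 16 (Ti(OiPr)4, D-(−)-diisopropyl tartrate, t-BuOOH, 4 Å sieves, CH2Cl2, −20 °C) touches only the allylic-alcohol alkene and gives the (2R,3R)-epoxy alcohol F4.
- NaAlH2(OCH2CH2OMe)2 in DME delivers hydride to C2 and gives the (S)-1,3-diol F5.
- TBSCl and imidazole silylate the primary hydroxyl to give the (S)-silyl ether F6.
- Mitsunobu reaction with 8 (PPh3, DIAD, toluene, 0 °C) inverts the benzylic centre to give the (R)-aryl ether F7.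
- Bu4NF then gives 21.

**3. Step 5.** A bromonium ion may form at the prenyl alkene, or the ring may be brominated a second time.

The fallback introduces bromine through a carbanion, which cannot touch the alkene. It sets out from 7 and comes back at 8.
- Ethyl vinyl ether and PPTS give the 1-ethoxyethyl ether F8.
- n-BuLi (THF, 0 °C) metalates the position between the two acetal oxygens to give the aryllithium F9. The two free ring positions are equivalent.
- 1,2-Dibromo-1,1,2,2-tetrachloroethane at −78 °C gives the bromo ethoxyethyl ether F10.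
- PPTS in MeOH at rt removes the ethoxyethyl acetal, while the aryl MOM ethers persist, and gives 8.

## Further compounds

F1 | step 15 | lithium (R)-3-aryl-3-(2-bromoaryloxy)propanoate | [Li+].[O-]C(=O)C[C@@H](Oc1cc(OCOC)c(CC=C(C)C)c(OCOC)c1Br)c1cc(CC=C(C)C)c(OCOC)c(CC=C(C)C)c1
F2 | step 15 | lithium (R)-3-aryl-3-(2-lithioaryloxy)propanoate | [Li+].[O-]C(=O)C[C@@H](Oc1cc(OCOC)c(CC=C(C)C)c(OCOC)c1[Li])c1cc(CC=C(C)C)c(OCOC)c(CC=C(C)C)c1
F3 | step 15 | dilithium (2R)-chroman-4,4-diolate | CC(C)=CCc1cc([C@H]2CC([O-])([O-])c3c(cc(OCOC)c(CC=C(C)C)c3OCOC)O2)cc(CC=C(C)C)c1OCOC.[Li+].[Li+]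
F4 | step 11 | {(2R,3R)-3-[4-(methoxymethoxy)-3,5-bis(3-methylbut-2-enyl)phenyl]oxiran-2-yl}methanol | COCOc1c(CC=C(C)C)cc(cc1CC=C(C)C)[C@@H]2[C@H](O2)CO
F5 | step 11 | (S)-1-[4-(methoxymethoxy)-3,5-bis(3-methylbut-2-enyl)phenyl]propane-1,3-diol | OCC[C@H](O)c1cc(CC=C(C)C)c(OCOC)c(CC=C(C)C)c1
F6 | step 11 | (S)-3-(tert-butyldimethylsilyloxy)-1-[4-(methoxymethoxy)-3,5-bis(3-methylbut-2-enyl)phenyl]propan-1-ol | CC(C)(C)[Si](C)(C)OCC[C@H](O)c1cc(CC=C(C)C)c(OCOC)c(CC=C(C)C)c1
F7 | step 11 | (R)-tert-butyldimethylsilyl ether of 21 | CC(C)(C)[Si](C)(C)OCC[C@@H](Oc1cc(OCOC)c(CC=C(C)C)c(OCOC)c1Br)c1cc(CC=C(C)C)c(OCOC)c(CC=C(C)C)c1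
F8 | step 5 | 5-(1-ethoxyethoxy)-1,3-bis(methoxymethoxy)-2-(3-methylbut-2-enyl)benzene | CCOC(C)Oc1cc(OCOC)c(CC=C(C)C)c(OCOC)c1
F9 | step 5 | 2-(1-ethoxyethoxy)-4,6-bis(methoxymethoxy)-5-(3-methylbut-2-enyl)phenyllithium | CCOC(C)Oc1cc(OCOC)c(CC=C(C)C)c(OCOC)c1[Li]
F10 | step 5 | 2-bromo-1-(1-ethoxyethoxy)-3,5-bis(methoxymethoxy)-4-(3-methylbut-2-enyl)benzene | CCOC(C)Oc1cc(OCOC)c(CC=C(C)C)c(OCOC)c1Br
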